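## Retrosynthetic overview

1. Last disconnection: the veratroyl ester C–O bond, giving the all-cis diol 12 and 3,4-dimethoxybenzoyl chloride 13.
2. Diol 12 comes, through aldehyde 11, from the six-membered aryl C-pentopyranoside 10 by a semipinacol ring contraction: the oxolane atoms O1, C2, C3, C4, C5 plus the exocyclic CH2 carbon on C3 are the six ring atoms of an oxane, in which that carbon (sugar C2) sits between the benzylic carbon and C3.
3. Enabling feature: oxolane C3 carries a one-carbon oxygenated branch and lies between the benzylic, O1-bearing C2 (a very good migrating carbon) and the oxygenated C4. In oxane 10 the free HO–C2 and the equatorial TsO–C3 are trans-diequatorial, so the ring bond C1–C2 is antiperiplanar to C3–OTs. The 1,3-cis aryl/OTs and 3,4-cis O4/OTs relations of the α-D-arabino series then become the all-cis array.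
4. Oxane 10 comes from D-arabinose (its C3 and C4 supply the chirality) by 1,2-trans C-arylation of the pivaloylated glycosyl bromide with an arylzinc bromide, deacylation and tin-directed 3-O-tosylation.
5. Ring order: the oxane ring is taken over from the pyranose and carried to step 7, where it is contracted to the oxolane; both benzene rings are bought.

Key step: step 7

Remark: the oxane intermediates are numbered as sugars (C1 aryl-bearing, C2–C4 oxygenated, C5 methylene, O5 ring oxygen) and the oxolanes as O1, C2–C5; the 4-hydroxyl of 10 is deliberately left free, on the assumption that the benzylic C1 migrates far more readily than C5.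

## Route

Step 1
Reactants: 1 D-arabinose
Product: 2 1,2,3,4-tetra-O-pivaloyl-D-arabinopyranose (anomeric mixture)
Conditions: PivCl (5 equiv), pyridine, DMAP (cat.), 0 °C to rt
Reagents that add atoms: pivaloyl chloride, CC(C)(C)C(Cl)=O
Why: Exhaustive O-acylation of the sugar in its pyranose form should give the tetraester without touching C2–C4; pivaloates are chosen because they survive the organozinc step and participate cleanly at C1.

Step 2
Reactants: 2 1,2,3,4-tetra-O-pivaloyl-D-arabinopyranose
Product: 3 2,3,4-tri-O-pivaloyl-β-D-arabinopyranosyl bromide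
Conditions: HBr (33% in AcOH), CH2Cl2, 0 °C to rt
Reagents that add atoms: hydrogen bromide, Br
Why: Acid-promoted exchange of the anomeric ester for bromide through the acyloxonium ion is the standard glycosyl bromide synthesis, and the anomeric effect should give the axial (1,2-cis) bromide from both anomers of 2.

Step 3
Reactants: 4 4-bromo-1,2-dimethoxybenzene
Product: 6 (3,4-dimethoxyphenyl)zinc bromide, via 3,4-dimethoxyphenyllithium 5 (not isolated)
Conditions: n-BuLi (1.0 equiv), toluene/n-Bu2O, −20 °C to 0 °C; then ZnBr2·LiBr (1.0 equiv) in n-Bu2O, 0 °C to rt; solution used as such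
Reagents that add atoms: zinc bromide, [Zn+2].[Br-].[Br-]
Why: Bromine–lithium exchange followed by transmetalation of the aryllithium onto one equivalent of ZnBr2 should give the arylzinc bromide (as its LiBr adduct) in the ether/toluene medium that the catalyst-free C-glycosylation needs, so that each aryl bromide gives one zinc reagent and no aryl group is lost.

Step 4
Reactants: 3 2,3,4-tri-O-pivaloyl-β-D-arabinopyranosyl bromide, 6 (3,4-dimethoxyphenyl)zinc bromide
Product: 7 (1R)-1,5-anhydro-1-C-(3,4-dimethoxyphenyl)-2,3,4-tri-O-pivaloyl-D-arabinitol (α-C-arabinopyranoside with equatorial aryl trans to O2)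
Conditions: 6 (1.5 equiv), toluene/n-Bu2O, 90 °C
Reagents that add atoms: none
Why: In this arylzinc C-glycosylation of a 2-O-acyl glycosyl bromide (aryl transfer from an arylzinc halide in a weakly coordinating solvent without a transition metal), zinc-assisted ionization lets the O2 pivaloate form the cis-fused acyloxonium ion, and aryl transfer to C1 from the opposite face should set the 1,2-trans (equatorial aryl) stereocentre.

Step 5
Reactants: 7 (1R)-1,5-anhydro-1-C-(3,4-dimethoxyphenyl)-2,3,4-tri-O-pivaloyl-D-arabinitol
Product: 8 (1R)-1,5-anhydro-1-C-(3,4-dimethoxyphenyl)-D-arabinitol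
Conditions: NaOMe, MeOH, 50 °C
Reagents that add atoms: none
Why: Zemplén transesterification should remove the three pivaloates while the C-glycosidic bond and all stereocentres stay inert to methoxide.

Step 6
Reactants: 8 (1R)-1,5-anhydro-1-C-(3,4-dimethoxyphenyl)-D-arabinitol
Product: 10 (1R)-1,5-anhydro-1-C-(3,4-dimethoxyphenyl)-3-O-(p-tolylsulfonyl)-D-arabinitol, via 3,4-O-dibutylstannylene acetal 9 (not isolated)
Conditions: Bu2SnO (1.1 equiv), MeOH, reflux; evaporation; TsCl (1.1 equiv), 1,4-dioxane, rt
Reagents that add atoms: p-toluenesulfonyl chloride, Cc1ccc(cc1)S(Cl)(=O)=O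
Why: In stannylene-directed sulfonylation the five-membered tin acetal forms on the cis-3,4-diol and activates its equatorial oxygen O3, as is known for galacto- and arabino-configured pyranosides, so the leaving group should go on C3 with O2 and O4 left free.

Step 7
Reactants: 10 (1R)-1,5-anhydro-1-C-(3,4-dimethoxyphenyl)-3-O-(p-tolylsulfonyl)-D-arabinitol
Product: 12 [(2S,3R,4S)-2-(3,4-dimethoxyphenyl)-4-hydroxyoxolan-3-yl]methanol, via all-cis aldehyde 11 (not isolated)
Conditions: LiEt3BH (4 equiv), THF, 0 °C to rt; then H2O
Reagents that add atoms: none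
Why: LiEt3BH deprotonates the hydroxyls, the C2 alkoxide pushes while the ring bond C1–C2, antiperiplanar to the equatorial C3–OTs bond in the chair, migrates from C2 to C3 with loss of tosylate (semipinacol 1,2-shift), and the aldehyde 11 so formed is reduced at once by the excess hydride. The closest known reaction type is the LiEt3BH- or base-induced ring contraction of pyranoside hydroxy sulfonates to C-(hydroxymethyl) furanosides, a cyclic case of the pinacol-type rearrangement of 2-sulfonyloxy alcohols. The oxolane ring (O5, C1, C3, C4, C5) is closed by this suprafacial 1,2-carbon shift, an intramolecular back-side displacement at C3 by the migrating σ bond, not by a separate cyclisation. The new stereocentre C3 is fixed by stereospecific inversion at C3 with retention at the migrating C1, so the formyl carbon ends on the face the tosylate left, cis to the aryl group (1,3-cis to OTs in 10) and cis to O4 (3,4-cis to OTs in 10), while C1 and C4 are carried over unchanged. The step needs migration of C1 and not of C5 (also antiperiplanar and pushed by the 4-alkoxide), which the benzylic, O5-bearing, dimethoxyphenyl-stabilised character of C1 should secure, and it needs contraction to outrun 2,3-epoxide closure, which the chair should secure because the ring flip required for epoxide closure would place aryl and tosylate syn-diaxial. Immediate reduction of 11 should prevent epimerisation at C3, retro-aldol cleavage and β-elimination of the crowded all-cis aldehyde.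

Step 8
Reactants: 12 [(2S,3R,4S)-2-(3,4-dimethoxyphenyl)-4-hydroxyoxolan-3-yl]methanol, 13 3,4-dimethoxybenzoyl chloride
Product: 14 [(2S,3R,4S)-2-(3,4-dimethoxyphenyl)-4-hydroxyoxolan-3-yl]methyl 3,4-dimethoxybenzoate
Conditions: 2,4,6-collidine, CH2Cl2, −40 °C to 0 °C
Reagents that add atoms: none
Why: Chemoselective acylation with an acid chloride and a hindered pyridine base at low temperature should esterify the primary hydroxyl much faster than the secondary ring hydroxyl on the crowded all-cis face, without affecting any stereocentre.

## Compound list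

1 | D-arabinose (drawn as the open-chain aldehyde; it reacts as the pyranose) | O=C[C@@H](O)[C@H](O)[C@H](O)CO | starting material
2 | 1,2,3,4-tetra-O-pivaloyl-D-arabinopyranose (anomeric mixture, C1 left undefined) | CC(C)(C)C(=O)OC1OC[C@@H](OC(=O)C(C)(C)C)[C@@H](OC(=O)C(C)(C)C)[C@@H]1OC(=O)C(C)(C)C | intermediate
3 | 2,3,4-tri-O-pivaloyl-β-D-arabinopyranosyl bromide (bromide axial, cis to O2) | Br[C@@H]1OC[C@@H](OC(=O)C(C)(C)C)[C@@H](OC(=O)C(C)(C)C)[C@@H]1OC(=O)C(C)(C)C | intermediate
4 | 4-bromo-1,2-dimethoxybenzene (4-bromoveratrole) | COc1ccc(Br)cc1OC | starting material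
5 | 3,4-dimethoxyphenyllithium | [Li]c1ccc(OC)c(OC)c1 | intermediate
6 | (3,4-dimethoxyphenyl)zinc bromide (in solution as its LiBr adduct) | COc1ccc([Zn]Br)cc1OC | intermediate
7 | (1R)-1,5-anhydro-1-C-(3,4-dimethoxyphenyl)-2,3,4-tri-O-pivaloyl-D-arabinitol | COc1ccc(cc1OC)[C@H]1OC[C@@H](OC(=O)C(C)(C)C)[C@@H](OC(=O)C(C)(C)C)[C@@H]1OC(=O)C(C)(C)C | intermediate
8 | (1R)-1,5-anhydro-1-C-(3,4-dimethoxyphenyl)-D-arabinitol (aryl, O2 and O3 equatorial, O4 axial) | COc1ccc(cc1OC)[C@H]1OC[C@@H](O)[C@@H](O)[C@@H]1O | intermediate
9 | 3,4-O-dibutylstannylene acetal of 8 (tin bridging the cis O3 and O4) | COc1ccc(cc1OC)[C@H]1OC[C@H]2O[Sn](CCCC)(CCCC)O[C@H]2[C@@H]1O | intermediate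
10 | (1R)-1,5-anhydro-1-C-(3,4-dimethoxyphenyl)-3-O-(p-tolylsulfonyl)-D-arabinitol | COc1ccc(cc1OC)[C@H]1OC[C@@H](O)[C@@H](OS(=O)(=O)c2ccc(C)cc2)[C@@H]1O | intermediate
11 | (2S,3R,4S)-2-(3,4-dimethoxyphenyl)-4-hydroxyoxolane-3-carbaldehyde (all-cis; present as its lithium alkoxide) | O=C[C@@H]1[C@H](O)CO[C@@H]1c1ccc(OC)c(OC)c1 | intermediate
12 | [(2S,3R,4S)-2-(3,4-dimethoxyphenyl)-4-hydroxyoxolan-3-yl]methanol (all-cis) | OC[C@@H]1[C@H](O)CO[C@@H]1c1ccc(OC)c(OC)c1 | intermediate
13 | 3,4-dimethoxybenzoyl chloride | COc1ccc(C(Cl)=O)cc1OC | starting material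
14 | [(2S,3R,4S)-2-(3,4-dimethoxyphenyl)-4-hydroxyoxolan-3-yl]methyl 3,4-dimethoxybenzoate | COc1ccc(C(=O)OC[C@@H]2[C@H](O)CO[C@@H]2c2ccc(OC)c(OC)c2)cc1OC | target

## Step count and risks

Total step count: 8. Longest linear sequence: 7 steps (steps 1, 2, 4, 5, 6, 7 and 8, from D-arabinose).

Steps most likely to fail:

Step 7 (key step). What may go wrong: the 4-alkoxide may take over the push so that C5 migrates instead of C1; the 2-alkoxide may close onto C3 to an epoxide that hydride then opens to deoxy products; or hydride may simply cleave the sulfonate. Fallback (O4 blocked and O2 set free only in the flask; it sets out from triol 8 and comes back to the route at target 14, replacing steps 6 to 8): acetonation of the cis-3,4-diol of 8 (2,2-dimethoxypropane, CSA, acetone) should give the 3,4-O-isopropylidene acetal F1. Ac2O/pyridine then gives its 2-O-acetate F2, and aqueous AcOH at 40 °C removes the acetal to leave the 2-O-acetyl 3,4-diol F3. Bu2SnO (toluene, reflux) followed by TsCl sulfonylates the equatorial O3 to the 3-O-tosylate F4, and TESOTf/2,6-lutidine silylates the remaining axial O4 to give the 4-O-triethylsilyl ether F5. LiEt3BH in THF then cleaves the acetate reductively; the liberated 2-alkoxide is the only possible push, and the same 1,2-shift and in-flask reduction should give the all-cis 4-O-triethylsilyl alcohol F6. Acylation with 13 (pyridine, DMAP) gives the silylated ester F7, and HF·pyridine in THF removes the silyl group to reach 14. This sequence also bypasses the regiochemical question of step 6, because F3 offers only the cis-diol to the tin reagent.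

Step 4. What may go wrong: sluggish aryl transfer from the monoarylzinc bromide, erosion of the 1,2-trans selectivity, aryl attack at the acyloxonium carbon instead of C1, or thermal elimination of the bromide to the glycal. Fallback (sets out from tetrapivaloate 2, comes back at 7): Friedel–Crafts C-glycosylation of 1,2-dimethoxybenzene with 2 under SnCl4/AgOCOCF3 in CH2Cl2 (0 °C to rt). The anomeric pivaloate ionises, the O2 pivaloate again shields its face, and the arene attacks through the position para to a methoxy group to give the equatorial aryl glycoside. This fallback makes no new compound (F0) and removes steps 2 and 3.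

Step 8. What may go wrong: competing acylation of the secondary hydroxyl, or acyl migration onto it during work-up. Fallback (sets out from diol 12, comes back at 14): Mitsunobu reaction of 12 with 3,4-dimethoxybenzoic acid (PPh3, DIAD, THF, 0 °C). Here the ester C–O bond is formed by carboxylate displacement at the activated primary carbon instead of by acyl transfer to oxygen, so the hindered secondary hydroxyl should stay untouched. This fallback makes no new compound (F0).

## Further compounds

F1 | step 7 | 3,4-O-isopropylidene acetal of triol 8 (2-hydroxyl free) | COc1ccc(cc1OC)[C@H]1OC[C@H]2OC(C)(C)O[C@H]2[C@@H]1O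
F2 | step 7 | 2-O-acetyl-3,4-O-isopropylidene derivative of 8 | COc1ccc(cc1OC)[C@H]1OC[C@H]2OC(C)(C)O[C@H]2[C@@H]1OC(C)=O
F3 | step 7 | 2-O-acetyl derivative of 8 (3,4-diol free) | COc1ccc(cc1OC)[C@H]1OC[C@@H](O)[C@@H](O)[C@@H]1OC(C)=O
F4 | step 7 | 2-O-acetyl-3-O-(p-tolylsulfonyl) derivative of 8 (4-hydroxyl free) | COc1ccc(cc1OC)[C@H]1OC[C@@H](O)[C@@H](OS(=O)(=O)c2ccc(C)cc2)[C@@H]1OC(C)=O
F5 | step 7 | 2-O-acetyl-3-O-(p-tolylsulfonyl)-4-O-triethylsilyl derivative of 8 | COc1ccc(cc1OC)[C@H]1OC[C@@H](O[Si](CC)(CC)CC)[C@@H](OS(=O)(=O)c2ccc(C)cc2)[C@@H]1OC(C)=O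
F6 | step 7 | all-cis 4-O-triethylsilyl ether of diol 12 (primary hydroxyl free) | OC[C@@H]1[C@H](O[Si](CC)(CC)CC)CO[C@@H]1c1ccc(OC)c(OC)c1
F7 | step 7 | 4-O-triethylsilyl ether of target 14 | COc1ccc(C(=O)OC[C@@H]2[C@H](O[Si](CC)(CC)CC)CO[C@@H]2c2ccc(OC)c(OC)c2)cc1OC
F0 | step 4 | none | none
F0 | step 8 | none | none
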